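**Retrosynthetic overview**

- The strategy rests on the quinone ring of the naphthazarin: C1(=O)–C2(side chain)=C3(H)–C4(=O), fused through C4a/C8a to the 5,8-dioxygenated benzenoid ring. C1, C4, C4a and C8a map onto 3,6-dimethoxybenzocyclobutene-1,2-dione 6, and C2=C3 onto a terminal alkyne that already carries the C1' stereocentre.
- Target 28 comes from ester 26 by oxidative demethylation; 26 from alcohol 22 and acid 25; 22 from silyl ether 21.
- Quinone 21 comes from the strain-release ring expansion of alkynyl carbinol 18, which forms C1–C2. Carbinol 18 comes from dione 6 and the lithium acetylide of alkyne 16.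
- Dione 6 comes from bromoarene 1 and ketene acetal 2 by aryne [2+2], hydrolysis, gem-dibromination and hydrolysis. Alkyne 16 comes from acid 7 and silylacetylene 10 through an ynone and an asymmetric transfer hydrogenation that sets C1' as (R).
- Ring order: the benzenoid ring is present from the start, the four-membered ring is built in step 1, and it is expanded to the quinone ring in step 10.

Key step: step 10

Remark: the target is a naphthazarin whose tautomers interconvert rapidly, so the tautomer drawn in the target SMILES stands for the compound; carbinol 18 is used as the mixture of its two carbinol epimers, since that centre becomes the C4 carbonyl.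

**Route**

Step 1
Reactants: 1 2-bromo-1,4-dimethoxybenzene; 2 1,1-diethoxyethene
Product: 4 3,6-dimethoxybenzocyclobuten-1(2H)-one, via diethyl ketal 3 (not isolated)
Conditions: NaNH2 (2.5 equiv), 2 (2 equiv), THF, reflux; then 1 M aq. HCl, THF, rt
Reagents that add atoms: water, O
Why: Dehydrobromination gives the symmetrical 3,6-dimethoxybenzyne, whose aryne [2+2] cycloaddition with the ketene acetal can give only one regioisomer, and ketal hydrolysis then releases the benzocyclobutenone.

Step 2
Reactants: 4 3,6-dimethoxybenzocyclobuten-1(2H)-one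
Product: 5 2,2-dibromo-3,6-dimethoxybenzocyclobuten-1(2H)-one
Conditions: NBS (2.2 equiv), (PhCO2)2 (cat.), CCl4 or PhCF3, reflux
Reagents that add atoms: N-bromosuccinimide, O=C1CCC(=O)N1Br
Why: Wohl–Ziegler radical bromination should take place twice at the only benzylic, carbonyl-activated CH2, while the non-polar radical conditions disfavour electrophilic bromination of the dimethoxyarene.

Step 3
Reactants: 5 2,2-dibromo-3,6-dimethoxybenzocyclobuten-1(2H)-one
Product: 6 3,6-dimethoxybenzocyclobutene-1,2-dione
Conditions: AgOCOCF3 (2.2 equiv), MeCN/H2O, rt to 50 °C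
Reagents that add atoms: water, O
Why: Silver-assisted hydrolysis of a benzylic gem-dibromide gives the second carbonyl under acidic conditions, which the base-sensitive strained dione should tolerate.

Step 4
Reactants: 7 4-methylpent-3-enoic acid
Product: 9 N-methoxy-N,4-dimethylpent-3-enamide, via acyl imidazolide 8 (not isolated)
Conditions: CDI (1.1 equiv), CH2Cl2, 0 °C to rt; then MeNH(OMe)·HCl (1.2 equiv), rt
Reagents that add atoms: N,O-dimethylhydroxylamine hydrochloride, CNOC.Cl
Why: Weinreb amide formation through the acyl imidazolide runs near neutrality, so the β,γ-double bond should not move into conjugation.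

Step 5
Reactants: 9 N-methoxy-N,4-dimethylpent-3-enamide; 10 ethynyltrimethylsilane
Product: 13 6-methyl-1-(trimethylsilyl)hept-5-en-1-yn-3-one, via lithium (trimethylsilyl)acetylide 11 (not isolated), via lithium hemiaminal adduct 12 (not isolated)
Conditions: 10, n-BuLi, THF, −78 °C; then 9, −78 to 0 °C; cold aq. NH4Cl
Reagents that add atoms: none
Why: In the Weinreb ketone synthesis the chelated tetrahedral adduct persists until the cold, weakly acidic quench, which prevents over-addition and limits isomerisation of the prenyl ketone.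

Step 6
Reactants: 13 6-methyl-1-(trimethylsilyl)hept-5-en-1-yn-3-one
Product: 14 (R)-6-methyl-1-(trimethylsilyl)hept-5-en-1-yn-3-ol
Conditions: Ru[(R,R)-TsNCH(Ph)CH(Ph)NH](p-cymene) (1 mol %), i-PrOH, rt
Reagents that add atoms: none
Why: In the Noyori asymmetric transfer hydrogenation of an alkynyl ketone the alkynyl group takes the place that an aryl group occupies in aryl ketone reductions, so the (R,R)-ligand should deliver hydride to the face that gives the (R)-carbinol (to be confirmed by Mosher ester analysis), and the base-free amido complex should leave the β,γ-alkene in place.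

Step 7
Reactants: 14 (R)-6-methyl-1-(trimethylsilyl)hept-5-en-1-yn-3-ol
Product: 15 (R)-3-(tert-butyldimethylsilyloxy)-6-methyl-1-(trimethylsilyl)hept-5-en-1-yne
Conditions: TBSCl, imidazole, DMF, rt
Reagents that add atoms: tert-butyldimethylsilyl chloride, CC(C)(C)[Si](C)(C)Cl
Why: Standard silylation of a secondary propargylic alcohol does not touch the stereocentre.

Step 8
Reactants: 15 (R)-3-(tert-butyldimethylsilyloxy)-6-methyl-1-(trimethylsilyl)hept-5-en-1-yne
Product: 16 (R)-3-(tert-butyldimethylsilyloxy)-6-methylhept-5-en-1-yne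
Conditions: K2CO3 (0.2 equiv), MeOH, rt
Reagents that add atoms: none
Why: Methanolysis cleaves the alkynyl C–Si bond selectively, while the secondary tert-butyldimethylsilyl ether is stable to these conditions.

Step 9
Reactants: 16 (R)-3-(tert-butyldimethylsilyloxy)-6-methylhept-5-en-1-yne; 6 3,6-dimethoxybenzocyclobutene-1,2-dione
Product: 18 2-hydroxy-3,6-dimethoxy-2-[(R)-3-(tert-butyldimethylsilyloxy)-6-methylhept-5-en-1-ynyl]benzocyclobuten-1(2H)-one (both carbinol epimers), via lithium acetylide 17 (not isolated)
Conditions: 16, n-BuLi, THF, −78 °C; cannulate into 6 in THF, −78 °C; aq. NH4Cl at −78 °C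
Reagents that add atoms: none
Why: 1,2-Addition of an alkynyllithium to the symmetrical dione has no regiochemical issue, the resulting alkoxide deactivates the second carbonyl against further addition, and the cold quench prevents alkoxide-triggered opening of the four-membered ring.

Step 10
Reactants: 18 2-hydroxy-3,6-dimethoxy-2-[(R)-3-(tert-butyldimethylsilyloxy)-6-methylhept-5-en-1-ynyl]benzocyclobuten-1(2H)-one
Product: 21 (R)-2-[1-(tert-butyldimethylsilyloxy)-4-methylpent-3-enyl]-5,8-dimethoxy-1,4-naphthoquinone, via o-quinoid alkynylketene 19 (not isolated), via aryl/aryloxyl diradical 20 (not isolated)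
Conditions: p-xylene (0.01 M, degassed), 138 °C
Reagents that add atoms: none
Why: Relief of four-ring strain drives a thermal 4π electrocyclic opening in which the hydroxyl rotates outward, giving the o-quinoid ketene 19 with the alkynyl group held next to the ketene carbon. That carbon then bonds to the distal alkyne carbon (C1–C2) to give diradical 20, a σ-radical at C3 and an aryloxyl radical, and transfer of the hydroxyl hydrogen to C3 gives the quinone. The closest known reaction is the Moore rearrangement of 4-alkynyl-4-hydroxycyclobutenones, including benzo-fused cases, to quinones. The quinone ring is the one ring closed, in a 6-endo mode with respect to the alkyne. No stereocentre is formed, and C1' takes no part in the bond reorganisation and sees neither acid nor base, so it should stay (R). The step needs six-membered closure to win over five-membered closure to an alkylidene indanedione; the alkyl-type alkyne terminus, which gives no stabilisation to an exocyclic vinyl radical, and the free hydroxyl as internal hydrogen donor secure this, with high dilution and exclusion of oxygen suppressing intermolecular radical paths.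

Step 11
Reactants: 21 (R)-2-[1-(tert-butyldimethylsilyloxy)-4-methylpent-3-enyl]-5,8-dimethoxy-1,4-naphthoquinone
Product: 22 (R)-2-(1-hydroxy-4-methylpent-3-enyl)-5,8-dimethoxy-1,4-naphthoquinone
Conditions: Et3N·3HF, MeCN, rt
Reagents that add atoms: none
Why: Fluoride-mediated desilylation with a nearly neutral HF source avoids both base-induced tautomerisation at C1' and acid-catalysed cyclisation of the new hydroxyl onto the prenyl alkene.

Step 12
Reactants: 23 3-hydroxy-3-methylbutanoic acid
Product: 25 3-acetoxy-3-methylbutanoic acid, via mixed acetic anhydride 24 (not isolated)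
Conditions: AcCl (2.5 equiv), PhNMe2 (2.5 equiv), CH2Cl2, 0 °C to reflux; then H2O, THF, rt
Reagents that add atoms: acetyl chloride, CC(Cl)=O
Why: Acetylation of a tertiary alcohol with acetyl chloride and a weak amine base, which intercepts the HCl that would otherwise give the tertiary chloride, also acetylates the carboxyl group, and the mixed anhydride is hydrolysed back to the acid in the aqueous stage.

Step 13
Reactants: 22 (R)-2-(1-hydroxy-4-methylpent-3-enyl)-5,8-dimethoxy-1,4-naphthoquinone; 25 3-acetoxy-3-methylbutanoic acid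
Product: 26 (R)-1-(5,8-dimethoxy-1,4-dioxo-1,4-dihydronaphthalen-2-yl)-4-methylpent-3-enyl 3-acetoxy-3-methylbutanoate
Conditions: DCC (1.3 equiv), DMAP (0.1 equiv), CH2Cl2, 0 °C to rt
Reagents that add atoms: none
Why: Steglich esterification acylates the only free hydroxyl at oxygen, so the C1'–O bond is not broken and the (R) configuration is retained.

Step 14
Reactants: 26 (R)-1-(5,8-dimethoxy-1,4-dioxo-1,4-dihydronaphthalen-2-yl)-4-methylpent-3-enyl 3-acetoxy-3-methylbutanoate
Product: 28 (R)-1-(5,8-dihydroxy-1,4-dioxo-1,4-dihydronaphthalen-2-yl)-4-methylpent-3-enyl 3-acetoxy-3-methylbutanoate (target), via naphthalene-1,4,5,8-tetraone 27 (not isolated)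
Conditions: AgO (5 equiv), 6 M HNO3, 1,4-dioxane, rt, a few minutes; then aq. Na2S2O4, CHCl3, rt
Reagents that add atoms: water, O
Why: Oxidative demethylation of the p-dimethoxy ring with AgO and nitric acid should give the diquinone with loss of methanol, and two-electron reduction with dithionite then gives the naphthazarin without touching the C1' ester.

**Compound list**

1 | 2-bromo-1,4-dimethoxybenzene | COc1ccc(OC)c(Br)c1 | starting material
2 | 1,1-diethoxyethene | C=C(OCC)OCC | starting material
3 | 7,7-diethoxy-2,5-dimethoxybicyclo[4.2.0]octa-1,3,5-triene (diethyl ketal of 4) | CCOC1(OCC)Cc2c(OC)ccc(OC)c21 | intermediate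
4 | 3,6-dimethoxybenzocyclobuten-1(2H)-one | O=C1Cc2c(OC)ccc(OC)c21 | intermediate
5 | 2,2-dibromo-3,6-dimethoxybenzocyclobuten-1(2H)-one | O=C1c2c(OC)ccc(OC)c2C1(Br)Br | intermediate
6 | 3,6-dimethoxybenzocyclobutene-1,2-dione | O=C1C(=O)c2c(OC)ccc(OC)c21 | intermediate
7 | 4-methylpent-3-enoic acid | CC(C)=CCC(=O)O | starting material
8 | 1-(1H-imidazol-1-yl)-4-methylpent-3-en-1-one (acyl imidazolide) | CC(C)=CCC(=O)n1ccnc1 | intermediate
9 | N-methoxy-N,4-dimethylpent-3-enamide | CC(C)=CCC(=O)N(C)OC | intermediate
10 | ethynyltrimethylsilane | C#C[Si](C)(C)C | starting material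
11 | lithium (trimethylsilyl)acetylide | [Li]C#C[Si](C)(C)C | intermediate
12 | lithium hemiaminal adduct of 9 and 11 | CC(C)=CCC(O[Li])(C#C[Si](C)(C)C)N(C)OC | intermediate
13 | 6-methyl-1-(trimethylsilyl)hept-5-en-1-yn-3-one | CC(C)=CCC(=O)C#C[Si](C)(C)C | intermediate
14 | (R)-6-methyl-1-(trimethylsilyl)hept-5-en-1-yn-3-ol | CC(C)=CC[C@@H](O)C#C[Si](C)(C)C | intermediate
15 | (R)-3-(tert-butyldimethylsilyloxy)-6-methyl-1-(trimethylsilyl)hept-5-en-1-yne | CC(C)=CC[C@@H](O[Si](C)(C)C(C)(C)C)C#C[Si](C)(C)C | intermediate
16 | (R)-3-(tert-butyldimethylsilyloxy)-6-methylhept-5-en-1-yne | CC(C)=CC[C@@H](O[Si](C)(C)C(C)(C)C)C#C | intermediate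
17 | lithium acetylide of 16 | CC(C)=CC[C@@H](O[Si](C)(C)C(C)(C)C)C#C[Li] | intermediate
18 | 2-hydroxy-3,6-dimethoxy-2-[(R)-3-(tert-butyldimethylsilyloxy)-6-methylhept-5-en-1-ynyl]benzocyclobuten-1(2H)-one, both carbinol epimers | CC(C)=CC[C@@H](O[Si](C)(C)C(C)(C)C)C#CC1(O)C(=O)c2c(OC)ccc(OC)c12 | intermediate
19 | o-quinoid hydroxy(alkynyl)ketene from ring opening of 18 | CC(C)=CC[C@@H](O[Si](C)(C)C(C)(C)C)C#CC(O)=C1C(=C=O)C(OC)=CC=C1OC | intermediate
20 | 4-hydroxy-1-oxyl-naphthalen-3-yl diradical carrying the (R)-side chain at C2 | CC(C)=CC[C@@H](O[Si](C)(C)C(C)(C)C)c1[c]c(O)c2c(OC)ccc(OC)c2c1[O] | intermediate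
21 | (R)-2-[1-(tert-butyldimethylsilyloxy)-4-methylpent-3-enyl]-5,8-dimethoxy-1,4-naphthoquinone | CC(C)=CC[C@@H](O[Si](C)(C)C(C)(C)C)C1=CC(=O)c2c(OC)ccc(OC)c2C1=O | intermediate
22 | (R)-2-(1-hydroxy-4-methylpent-3-enyl)-5,8-dimethoxy-1,4-naphthoquinone | CC(C)=CC[C@@H](O)C1=CC(=O)c2c(OC)ccc(OC)c2C1=O | intermediate
23 | 3-hydroxy-3-methylbutanoic acid | CC(C)(O)CC(=O)O | starting material
24 | acetic 3-acetoxy-3-methylbutanoic anhydride | CC(=O)OC(C)(C)CC(=O)OC(C)=O | intermediate
25 | 3-acetoxy-3-methylbutanoic acid | CC(=O)OC(C)(C)CC(=O)O | intermediate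
26 | (R)-1-(5,8-dimethoxy-1,4-dioxo-1,4-dihydronaphthalen-2-yl)-4-methylpent-3-enyl 3-acetoxy-3-methylbutanoate | CC(=O)OC(C)(C)CC(=O)O[C@H](CC=C(C)C)C1=CC(=O)c2c(OC)ccc(OC)c2C1=O | intermediate
27 | (R)-1-(1,4,5,8-tetraoxo-1,4,5,8-tetrahydronaphthalen-2-yl)-4-methylpent-3-enyl 3-acetoxy-3-methylbutanoate | CC(=O)OC(C)(C)CC(=O)O[C@H](CC=C(C)C)C1=CC(=O)C2=C(C(=O)C=CC2=O)C1=O | intermediate
28 | (R)-1-(5,8-dihydroxy-1,4-dioxo-1,4-dihydronaphthalen-2-yl)-4-methylpent-3-enyl 3-acetoxy-3-methylbutanoate | CC(=O)OC(C)(C)CC(=O)O[C@H](CC=C(C)C)C1=CC(=O)c2c(O)ccc(O)c2C1=O | target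

**Step count**

Total: 14 steps. Longest linear sequence: 10 steps (steps 4, 5, 6, 7, 8, 9, 10, 11, 13, 14).

**Steps most likely to fail**

Step 10. The ketene carbon may close on the proximal alkyne carbon instead (five-membered closure to an alkylidene indanedione). The σ-radical at C3 may also abstract an allylic hydrogen from C2' of the side chain instead of the hydroxyl hydrogen, or the diradical may be lost to intermolecular reactions. The fallback replaces the diradical closure by a pericyclic one and sets out from carbinol 18. Semihydrogenation of the alkyne (H2, Pd/CaCO3 poisoned with Pb(OAc)2, quinoline, EtOAc, rt) should give the (Z)-alkenyl carbinol F1. Heating F1 in toluene at 110 °C should open the four-membered ring to the dienylketene F2, which closes by 6π electrocyclisation and tautomerises to the naphthalene-1,4-diol F3. Oxidation of F3 (Ag2O, Et2O, rt) returns to the route at quinone 21.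

Step 14. Nitric acid and the strong oxidant may degrade the side chain (loss of acetic acid from the tertiary acetate, attack on the trisubstituted alkene), and oxidation of the electron-poor dimethoxy ring may stop short. The fallback unveils the naphthazarin before the sensitive ester is installed and sets out from alcohol 22. Acetylation (Ac2O, pyridine) should give the acetate F4, a simple ester better suited to the oxidant. AgO/HNO3 in dioxane should then give the tetraone F5, reduced in the work-up with Na2S2O4 to acetylshikonin F6. Mild alkaline hydrolysis (1 M NaOH, under N2, then acidification) should give shikonin F7. Carbodiimide esterification of F7 with acid 25 (DCC, DMAP, CH2Cl2) should acylate only the side-chain hydroxyl, because the phenols are tied up in hydrogen bonds to the quinone carbonyls, and returns to the route at target 28.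

Step 13. The activated acyl derivative of acid 25 may lose acetate by base-induced β-elimination and deliver the 3-methylbut-2-enoate ester, or may rearrange to the N-acylurea before the hindered alcohol attacks. The fallback builds the acyl group in two stages and sets out from alcohol 22. Esterification with 3-hydroxy-3-methylbutanoic acid 23 (DCC, DMAP, CH2Cl2), which has no β-leaving group, should give the 3-hydroxy-3-methylbutanoate ester F8. Acid-catalysed acetylation of its tertiary hydroxyl (Ac2O, Sc(OTf)3 1 mol %, MeCN, −20 °C) returns to the route at ester 26.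

**Further compounds**

F1 | step 10 | 2-hydroxy-3,6-dimethoxy-2-[(R,Z)-3-(tert-butyldimethylsilyloxy)-6-methylhepta-1,5-dienyl]benzocyclobuten-1(2H)-one | CC(C)=CC[C@@H](O[Si](C)(C)C(C)(C)C)/C=C\C1(O)C(=O)c2c(OC)ccc(OC)c12
F2 | step 10 | o-quinoid hydroxy(dienyl)ketene from ring opening of F1 | CC(C)=CC[C@@H](O[Si](C)(C)C(C)(C)C)/C=C\C(O)=C1C(=C=O)C(OC)=CC=C1OC
F3 | step 10 | (R)-2-[1-(tert-butyldimethylsilyloxy)-4-methylpent-3-enyl]-5,8-dimethoxynaphthalene-1,4-diol | CC(C)=CC[C@@H](O[Si](C)(C)C(C)(C)C)c1cc(O)c2c(OC)ccc(OC)c2c1O
F4 | step 14 | (R)-1-(5,8-dimethoxy-1,4-dioxo-1,4-dihydronaphthalen-2-yl)-4-methylpent-3-enyl acetate | CC(=O)O[C@H](CC=C(C)C)C1=CC(=O)c2c(OC)ccc(OC)c2C1=O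
F5 | step 14 | (R)-1-(1,4,5,8-tetraoxo-1,4,5,8-tetrahydronaphthalen-2-yl)-4-methylpent-3-enyl acetate | CC(=O)O[C@H](CC=C(C)C)C1=CC(=O)C2=C(C(=O)C=CC2=O)C1=O
F6 | step 14 | acetylshikonin, (R)-1-(5,8-dihydroxy-1,4-dioxo-1,4-dihydronaphthalen-2-yl)-4-methylpent-3-enyl acetate | CC(=O)O[C@H](CC=C(C)C)C1=CC(=O)c2c(O)ccc(O)c2C1=O
F7 | step 14 | shikonin, (R)-5,8-dihydroxy-2-(1-hydroxy-4-methylpent-3-enyl)-1,4-naphthoquinone | CC(C)=CC[C@@H](O)C1=CC(=O)c2c(O)ccc(O)c2C1=O
F8 | step 13 | (R)-1-(5,8-dimethoxy-1,4-dioxo-1,4-dihydronaphthalen-2-yl)-4-methylpent-3-enyl 3-hydroxy-3-methylbutanoate | CC(C)(O)CC(=O)O[C@H](CC=C(C)C)C1=CC(=O)c2c(OC)ccc(OC)c2C1=O
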